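Readings and results were generated by integration on assumed constants; scatter was added.

all flasks: substrate 0.050 M
- Saturday's: partner 0.090 M; run made earlier
- Sunday's: partner 0.12 M; run made earlier
- east: partner 0.0750 M; time 30 min
- north-east: partner 0.220 M; time 30 min

- Saturday's (time / min: isomer of the product / %, substrate / %, target / %): 1.33: 1.1, 83.2, 8.1; 4.00: 2.1, 60.3, 18.8; 8.00: 3.0, 40.9, 26.4; 10.0: 3.5, 35.0, 28.4; 15.0: 3.7, 25.1, 32.5
- Sunday's (time / min: isomer of the product / %, substrate / %, target / %): 3.00: 2.5, 62.9, 20.0; 6.00: 3.9, 43.0, 28.6; 10.0: 4.8, 30.0, 36.3; 12.0: 6.0, 25.3, 37.8; 15.0: 4.3, 20.4, 39.0

(readings scatter by 0.5 percentage points)

* which of these there is most of at the end, counted by the substrate in it, east (substrate / target / isomer of the product)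
* which of these there is most of at the end, counted by the substrate in it, north-east (substrate / target / isomer of the product)
* how much there is at the end of the one of these that leads, in percent of the substrate charged: east
* how much there is at the end of the one of these that leads, in percent of the substrate charged: north-east

- a reading of substrate is of its free form alone

Step 1. I add up the last reading of each run, at 15.0 min. Substrate, target and isomer of the product leave a gap of 38.7% of the charge in Saturday's run and 36.3% in Sunday's, so something unseen holds substrate.

Step 2. I divide target by gap, then by the equivalents of partner per substrate. That gives 0.467 in Saturday's run and 0.448 in Sunday's. Their mean, 0.457, a reading with the scatter of those runs, is the split per equivalent, a kind of selectivity factor: target won against gap lost, for each equivalent of partner charged.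

Step 3. Isomer of the product stands at 0.112 of target, as the mean of those last readings. So each part of target ties up itself, that isomer, and a gap of one part over the split times the equivalents. That cost is 2.57 parts in east and 1.61 in north-east. Target is then the charge not left as substrate, divided by the cost.

Step 4. I guess the substrate left. For east I take Sunday's last reading, 20.4%; for north-east, half of it, 10.2%. The balance gives target 31.0% in east and 55.8% in north-east.

Step 5. The second way uses no balance. I draw a straight line through the two runs' target at 15.0 min against partner. It gives 29.2% for east and 60.7% for north-east. I let these stand for the end, though they are read at 15.0 min and the flasks run to 30 min.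

Step 6. In east the two ways stand 1.8 percentage points apart, and I trust them. In north-east they part by 4.9 points. The line there needs 2.37% of substrate left at 15.0 min, while Sunday's run, with less partner, still held 20.4%, so I hold the line to be the one that cheats. By my reckoning target leads in both flasks.

The forecast says target at 33% in east and target at 61% in north-east, both higher than my balance, and adds of north-east: “though this is an extrapolation”.

The flasks give target at 29.3% in east and target at 56.7% in north-east, the latter below the line.

    substrate + partner ⇌ target (K = 92.7 /M, k = 0.772 /M/min)
    substrate + partner ⇌ isomer of the product (K = 67.0 /M, k = 0.0900 /M/min)
    substrate ⇌ dormant form (K = 3.00, k = 0.0635 /min)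
    partner → decomposed reagent (k = 0.0457 /min)

The gap is the dormant form. With the substrate that actually stands, 19.1% in east and 9.37% in north-east, the balance gives 31.5% and 56.3%. A neighbour of north-east, charged with 0.088 M of partner, has 1.76 equiv, so its cost is 2.36 parts. Its substrate at the end is 17.7%, which gives 34.9% of target by the balance. That neighbour flask ends with 33.1% of target.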